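**Plan**

- Feature: with the heptane numbered from the catechol end (OAc on C3, OH on C5), the C5 oxygen (O5) and benzylic C1 are 1,5-related. O5, C1, C2, C3, C4 and C5 can therefore form one tetrahydropyran ring with the C3 acetate exocyclic, and because C1 is benzylic to the catechol ring, the C1–O5 bond can later be removed by hydrogenolysis.
- Retrosynthesis: re-form C1–O5 to reach a tribenzylated all-cis 2-aryl-tetrahydropyran-4-yl acetate. Cut C1–O5, C1–C2 and C3–OAc together (Prins) into an (R)-homoallylic alcohol, 3,4-bis(benzyloxy)benzaldehyde and acetic acid. Cut C4–C5 (carbonyl allylation) back to a 3-arylpropanol.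
- Forward: phenol benzylation, enantioselective allylation (C4–C5), Prins closure of the only ring with acetate capture, then one hydrogenolysis that removes three benzyl groups and reopens the ring.
- Stereochemistry: C5 (R) comes from the allylation catalyst. C3 (R) is relayed from C5 through the chair Prins transition state (4,6-cis on the ring equals 3,5-anti in the chain). The C1 centre made alongside disappears when C1 becomes CH2.

Key step: step 3

Assumption: the (S)-bisphosphine iridium C,O-benzoate catalyst is taken to deliver allyl to the aldehyde face that gives the (R)-carbinol in this n-alkyl series; the sense is to be checked by Mosher ester analysis before the key step, and the antipodal ligand would be used if it proves opposite.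

Step 1
Reactants: 1 3-(4-hydroxyphenyl)propan-1-ol
Product: 2 3-[4-(benzyloxy)phenyl]propan-1-ol
Conditions: BnBr (1.05 equiv), K2CO3, acetone, reflux
Reagents that add atoms: benzyl bromide, BrCc1ccccc1
Why: Williamson ether synthesis; carbonate deprotonates only the phenol, so alkylation should occur at the aryl oxygen and leave the primary alcohol free.

Step 2
Reactants: 2 3-[4-(benzyloxy)phenyl]propan-1-ol; 3 allyl acetate
Product: 5 (3R)-1-[4-(benzyloxy)phenyl]hex-5-en-3-ol, via 3-[4-(benzyloxy)phenyl]propanal 4 (not isolated)
Conditions: 3 (5 equiv), [Ir(cod)Cl]2 (2.5 mol %), (S)-BINAP (5 mol %), 4-chloro-3-nitrobenzoic acid (10 mol %), Cs2CO3 (20 mol %), THF, 100 °C (sealed tube)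
Reagents that add atoms: none
Why: Krische iridium-catalysed transfer-hydrogenative carbonyl allylation; the cyclometallated iridium complex dehydrogenates the primary alcohol to aldehyde 4, the resulting hydride turns allyl acetate into a chiral allyl-iridium species, and this adds through a closed chair transition state, so the ligand sets the carbinol centre (R); the secondary homoallylic alcohol is not re-oxidised.

Step 3
Reactants: 5 (3R)-1-[4-(benzyloxy)phenyl]hex-5-en-3-ol; 6 3,4-bis(benzyloxy)benzaldehyde; 7 acetic acid
Product: 8 all-cis (2R,4S,6R)-2-[3,4-bis(benzyloxy)phenyl]-6-{2-[4-(benzyloxy)phenyl]ethyl}oxan-4-yl acetate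
Conditions: 6 (1.2 equiv), BF3·OEt2 (2 equiv), AcOH (10 equiv), TMSOAc (4 equiv), CH2Cl2, 0 °C to rt
Reagents that add atoms: trimethylsilyl acetate, CC(=O)O[Si](C)(C)C (shares the acetate pool with acetic acid 7 and scavenges the water of condensation)
Why: BF3·OEt2, acting as an unconsumed promoter, condenses 5 and 6 to an (E)-oxocarbenium ion conjugated with the dialkoxyaryl ring; the terminal alkene carbon attacks C1 of that ion, and acetate then quenches the delocalised tetrahydropyran-4-yl cation at C3. This is a three-component Prins cyclization with carboxylate capture, a known reaction of homoallylic alcohols, aldehydes and acetic acid under BF3. The single ring (O5–C1–C2–C3–C4–C5) closes by 6-endo-trig attack of the alkene on the oxocarbenium carbon through a chair transition state. C1 is set by that chair, with the C5 side chain and the aryl group both equatorial (2,6-cis), and C3 is set by equatorial approach of acetate to the ring cation; the resulting all-cis ring has ring C4 labelled S only through a priority change and is spatially the 3R,5R-anti pair of the open chain. The step needs C5 to stay configurationally intact and acetate to enter equatorially: pairing an alkyl carbinol with an aryl aldehyde makes the 2-oxonia-Cope shift run uphill from the conjugated ion, and the absence of free water suppresses side-chain exchange.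

Step 4
Reactants: 8 all-cis (2R,4S,6R)-2-[3,4-bis(benzyloxy)phenyl]-6-{2-[4-(benzyloxy)phenyl]ethyl}oxan-4-yl acetate
Product: 10 (3R,5R)-1-(3,4-dihydroxyphenyl)-5-hydroxy-7-(4-hydroxyphenyl)heptan-3-yl acetate, via triphenolic oxan-4-yl acetate 9 (not isolated)
Conditions: H2 (4 atm), 20% Pd(OH)2/C, EtOAc–EtOH (1:1), rt
Reagents that add atoms: none
Why: Catalytic hydrogenolysis; the three aryl benzyl ethers should cleave first, and the ring C1–O5 bond, then a benzylic ether para to a free phenol, is hydrogenolysed so that C1 becomes CH2 and O5 the free C5 hydroxyl; C3 and C5 are not benzylic and keep their configuration, and the neutral medium at room temperature should keep the acetate on O3.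

**Compound list**

1 | 3-(4-hydroxyphenyl)propan-1-ol | OCCCc1ccc(O)cc1 | starting material
2 | 3-[4-(benzyloxy)phenyl]propan-1-ol | OCCCc1ccc(OCc2ccccc2)cc1 | intermediate
3 | allyl acetate (prop-2-en-1-yl acetate) | C=CCOC(C)=O | starting material
4 | 3-[4-(benzyloxy)phenyl]propanal | O=CCCc1ccc(OCc2ccccc2)cc1 | intermediate (not isolated)
5 | (3R)-1-[4-(benzyloxy)phenyl]hex-5-en-3-ol | C=CC[C@H](O)CCc1ccc(OCc2ccccc2)cc1 | intermediate
6 | 3,4-bis(benzyloxy)benzaldehyde | O=Cc1ccc(OCc2ccccc2)c(OCc2ccccc2)c1 | starting material
7 | acetic acid | CC(=O)O | starting material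
8 | all-cis (2R,4S,6R)-2-[3,4-bis(benzyloxy)phenyl]-6-{2-[4-(benzyloxy)phenyl]ethyl}oxan-4-yl acetate | CC(=O)O[C@@H]1C[C@H](c2ccc(OCc3ccccc3)c(OCc3ccccc3)c2)O[C@H](CCc2ccc(OCc3ccccc3)cc2)C1 | intermediate
9 | all-cis (2R,4S,6R)-2-(3,4-dihydroxyphenyl)-6-[2-(4-hydroxyphenyl)ethyl]oxan-4-yl acetate | CC(=O)O[C@@H]1C[C@H](c2ccc(O)c(O)c2)O[C@H](CCc2ccc(O)cc2)C1 | intermediate (not isolated)
10 | (3R,5R)-1-(3,4-dihydroxyphenyl)-5-hydroxy-7-(4-hydroxyphenyl)heptan-3-yl acetate | CC(=O)O[C@H](CCc1ccc(O)c(O)c1)C[C@H](O)CCc1ccc(O)cc1 | target

**Step count and risks**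

Total step count: 4. Longest linear sequence: 4 steps (1 → 2 → 5 → 8 → 10).

Steps most likely to fail:

Step 3. The aryl-stabilised oxocarbenium ion may cyclise slowly. That would leave time for hydrolytic side-chain exchange, for leakage through the 2-oxonia-Cope manifold into an ionisable benzylic centre (loss of optical purity), and for acid-induced ionisation of the benzylic ring C–O bond of the product. The fallback is a segment-coupling Prins reaction that generates the same cation without releasing water. It sets out from 5, which is esterified with 3,4-bis(benzyloxy)benzoic acid (DCC, DMAP, CH2Cl2) to give (3R)-1-[4-(benzyloxy)phenyl]hex-5-en-3-yl 3,4-bis(benzyloxy)benzoate F1. Reductive acetylation (DIBAL-H, CH2Cl2, −78 °C, then Ac2O, pyridine, DMAP) should give the α-acetoxy ether [3,4-bis(benzyloxy)phenyl]({(3R)-1-[4-(benzyloxy)phenyl]hex-5-en-3-yl}oxy)methyl acetate F2 as a mixture of acetal epimers. Ionisation with BF3·OEt2 and AcOH in hexanes–CH2Cl2 at 0 °C closes the same ring through the same chair, and the route is rejoined at 8.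

Step 4. Debenzylation should be fast, but hydrogenolysis of the ring benzylic C–O bond may stall at the triphenolic stage, and forcing it with acid, heat or long exposure invites 1,3-acetyl migration between O3 and O5. The fallback separates the two events and opens the ring by ionic hydrogenation. It sets out from 8, which is treated with Et3SiH and BF3·OEt2 in CH2Cl2 at −40 to 0 °C. The para-benzyloxy-stabilised benzylic cation is reduced by the silane, giving (3R,5R)-1-[3,4-bis(benzyloxy)phenyl]-7-[4-(benzyloxy)phenyl]-5-hydroxyheptan-3-yl acetate F3. A short neutral debenzylation (H2 1 atm, Pd/C, EtOAc, rt) then rejoins the route at 10.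

Step 2. Enantioselectivity may be insufficient, the sense of induction may be opposite to that assumed, or conversion at the alcohol oxidation level may be incomplete. The fallback uses a stoichiometric chiral allylborane on the isolated aldehyde. It sets out from 2, which is oxidised (Dess–Martin periodinane, CH2Cl2, rt) to aldehyde 4. Brown allylboration with (−)-B-allyldiisopinocampheylborane (from (−)-Ipc2BOMe and allylMgBr; Et2O, −78 °C; then NaOH, H2O2) should give the (R)-carbinol, the sense established for unbranched aliphatic aldehydes. The route is rejoined at 5, and the detour passes only through compounds already listed.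

**Further compounds**

F1 | step 3 | (3R)-1-[4-(benzyloxy)phenyl]hex-5-en-3-yl 3,4-bis(benzyloxy)benzoate | C=CC[C@@H](CCc1ccc(OCc2ccccc2)cc1)OC(=O)c1ccc(OCc2ccccc2)c(OCc2ccccc2)c1
F2 | step 3 | [3,4-bis(benzyloxy)phenyl]({(3R)-1-[4-(benzyloxy)phenyl]hex-5-en-3-yl}oxy)methyl acetate (both acetal epimers) | C=CC[C@@H](CCc1ccc(OCc2ccccc2)cc1)OC(OC(C)=O)c1ccc(OCc2ccccc2)c(OCc2ccccc2)c1
F3 | step 4 | (3R,5R)-1-[3,4-bis(benzyloxy)phenyl]-7-[4-(benzyloxy)phenyl]-5-hydroxyheptan-3-yl acetate | CC(=O)O[C@H](CCc1ccc(OCc2ccccc2)c(OCc2ccccc2)c1)C[C@H](O)CCc1ccc(OCc2ccccc2)cc1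
F0 | step 2 | none | none
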